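The route rests on cutting the C1–C2 bond (geranylgeraniol numbering) between the ester OCH2 carbon and the vinylic CH of the allylic linolenate. The key step exploits the E-trisubstituted C2=C3 alkene and its C3 methyl group. A terminal 1,5-enyne lacking both C1 and that methyl undergoes zirconium-catalysed syn-methylalumination. The alkenylalane is then cross-coupled in the same flask, under palladium catalysis, with iodomethyl α-linolenate. One operation thus installs the methyl group, fixes the alkene geometry, forms C1–C2 and delivers the finished ester without an alcohol stage or protecting group. The cyclohexene stereocentre C10 stems from a CBS reduction relayed by Johnson–Claisen rearrangement; C6=C7 comes from a first carboalumination.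

Key step: step 11

Remark: atom numbers follow geranylgeraniol numbering (C1 = OCH2, C10 = ring CH). Enone 1 is taken as a catalogue compound, and the sense of induction in step 1 follows the usual oxazaborolidine model with the alkenyl arm as the large group.

Step 1
Reactants: 1 2,4,4-trimethylcyclohex-2-en-1-one
Product: 2 (1R)-2,4,4-trimethylcyclohex-2-en-1-ol
Conditions: (S)-Me-CBS oxazaborolidine [(S)-1-methyl-3,3-diphenyltetrahydro-1H,3H-pyrrolo[1,2-c][1,3,2]oxazaborole] (0.1 equiv), catecholborane (1.5 equiv), toluene, −78 °C; aq NaOH work-up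
Reagents that add atoms: none
Why: Corey–Bakshi–Shibata reduction, in which the ketone binds to the oxazaborolidine boron with its larger α-methylated alkenyl arm turned away from the catalyst, so that hydride should reach one carbonyl face and set the carbinol carbon as R while the hindered alkene is spared at low temperature.

Step 2
Reactants: 2 (1R)-2,4,4-trimethylcyclohex-2-en-1-ol
Product: 4 ethyl 2-[(1S)-2,6,6-trimethylcyclohex-2-en-1-yl]acetate, via ketene acetal 3 (not isolated)
Conditions: MeC(OEt)3 (excess), EtCO2H (cat), 140–150 °C, EtOH distilled off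
Reagents that add atoms: triethyl orthoacetate, CC(OCC)(OCC)OCC
Why: Johnson–Claisen rearrangement, in which acid-catalysed exchange gives mixed ketene acetal 3 and its suprafacial [3,3] shift forms the new C–C bond on the ring face that carried oxygen, so the R carbinol centre is traded for the S centre C10 next to the gem-dimethyl carbon and the ring alkene moves into its final position.

Step 3
Reactants: 4 ethyl 2-[(1S)-2,6,6-trimethylcyclohex-2-en-1-yl]acetate
Product: 5 2-[(1S)-2,6,6-trimethylcyclohex-2-en-1-yl]ethan-1-ol
Conditions: LiAlH4, Et2O, 0 °C to rt; aq NaOH work-up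
Reagents that add atoms: none
Why: Standard LiAlH4 reduction of an ester to the primary alcohol, which touches neither the trisubstituted alkene nor the non-epimerisable ring stereocentre.

Step 4
Reactants: 5 2-[(1S)-2,6,6-trimethylcyclohex-2-en-1-yl]ethan-1-ol
Product: 6 (6S)-6-(2-iodoethyl)-1,5,5-trimethylcyclohex-1-ene
Conditions: I2, PPh3, imidazole, CH2Cl2, 0 °C to rt
Reagents that add atoms: iodine, II
Why: Appel-type (Garegg–Samuelsson) iodination, in which the alkoxyphosphonium ion of the unhindered primary alcohol is displaced by iodide in an SN2 step remote from the stereocentre.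

Step 5
Reactants: 6 (6S)-6-(2-iodoethyl)-1,5,5-trimethylcyclohex-1-ene
Product: 7 (6S)-6-(but-3-yn-1-yl)-1,5,5-trimethylcyclohex-1-ene
Conditions: LiC≡CH·H2NCH2CH2NH2, DMSO, rt
Reagents that add atoms: lithium acetylide (as ethylenediamine complex), [Li]C#C
Why: SN2 alkylation of lithium acetylide by a primary iodide in a dipolar aprotic solvent, a standard terminal-alkyne synthesis in which elimination should stay minor.

Step 6
Reactants: 7 (6S)-6-(but-3-yn-1-yl)-1,5,5-trimethylcyclohex-1-ene
Product: 9 (6S)-6-[(3E)-4-iodo-3-methylbut-3-en-1-yl]-1,5,5-trimethylcyclohex-1-ene, via alkenylalane 8 (not isolated)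
Conditions: AlMe3 (2 equiv), Cp2ZrCl2 (0.25 equiv), CH2Cl2, 0 °C to rt; then I2, THF, −30 to 0 °C
Reagents that add atoms: trimethylaluminium, C[Al](C)C; iodine, II
Why: Negishi zirconium-catalysed carboalumination adds methyl and aluminium syn to the terminal alkyne with methyl at the internal carbon, and iodinolysis of the C–Al bond of 8 with retention should give the E iodide that defines the C6=C7 geometry.

Step 7
Reactants: 9 (6S)-6-[(3E)-4-iodo-3-methylbut-3-en-1-yl]-1,5,5-trimethylcyclohex-1-ene; 10 (4-bromobut-1-yn-1-yl)trimethylsilane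
Product: 12 trimethyl{(5E)-6-methyl-8-[(1S)-2,6,6-trimethylcyclohex-2-en-1-yl]oct-5-en-1-yn-1-yl}silane, via alkylzinc bromide 11 (not isolated)
Conditions: 10, Zn dust, I2 (5 mol %), DMA, 80 °C; then 9, PdCl2(dppf) (3 mol %), THF, rt
Reagents that add atoms: none
Why: Negishi coupling, in which alkylzinc bromide 11 from direct zinc insertion couples with the alkenyl iodide under palladium catalysis with retention of alkene geometry, the bidentate dppf ligand favouring reductive elimination over β-hydride elimination.

Step 8
Reactants: 12 trimethyl{(5E)-6-methyl-8-[(1S)-2,6,6-trimethylcyclohex-2-en-1-yl]oct-5-en-1-yn-1-yl}silane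
Product: 13 (6S)-1,5,5-trimethyl-6-[(3E)-3-methyloct-3-en-7-yn-1-yl]cyclohex-1-ene
Conditions: K2CO3 (0.2 equiv), MeOH/THF, rt
Reagents that add atoms: none
Why: Base-catalysed methanolysis of the alkynyl C–Si bond (protodesilylation), mild enough to leave both alkenes and the stereocentre unchanged.

Step 9
Reactants: 14 α-linolenic acid, (9Z,12Z,15Z)-octadeca-9,12,15-trienoic acid
Product: 15 chloromethyl (9Z,12Z,15Z)-octadeca-9,12,15-trienoate
Conditions: ClCH2OSO2Cl, NaHCO3, Bu4NHSO4 (cat), CH2Cl2/H2O, 0 °C to rt
Reagents that add atoms: chloromethyl chlorosulfate, ClCOS(=O)(=O)Cl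
Why: Phase-transfer O-alkylation of the carboxylate, in which chlorosulfate is by far the better leaving group of the reagent, so the chloromethyl ester forms without touching the skipped all-Z triene.

Step 10
Reactants: 15 chloromethyl (9Z,12Z,15Z)-octadeca-9,12,15-trienoate
Product: 16 iodomethyl (9Z,12Z,15Z)-octadeca-9,12,15-trienoate
Conditions: NaI, acetone, rt, dark
Reagents that add atoms: sodium iodide, [Na+].[I-]
Why: Finkelstein halide exchange driven by precipitation of NaCl from acetone, giving the more reactive iodide under neutral conditions.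

Step 11
Reactants: 13 (6S)-1,5,5-trimethyl-6-[(3E)-3-methyloct-3-en-7-yn-1-yl]cyclohex-1-ene; 16 iodomethyl (9Z,12Z,15Z)-octadeca-9,12,15-trienoate
Product: 18 (2E,6E)-3,7-dimethyl-9-[(1S)-2,6,6-trimethylcyclohex-2-en-1-yl]nona-2,6-dien-1-yl (9Z,12Z,15Z)-octadeca-9,12,15-trienoate, via alkenylalane 17 (not isolated)
Conditions: 13, AlMe3 (2 equiv), Cp2ZrCl2 (0.2 equiv), CH2Cl2, 0 °C to rt; volatiles and free AlMe3 removed in vacuo; THF, 16 (1.2 equiv), Pd2(dba)3 (2.5 mol %), P(2-furyl)3 (10 mol %), ZnCl2 (0.2 equiv), 0 °C to rt, dark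
Reagents that add atoms: trimethylaluminium, C[Al](C)C
Why: Proposed new method: Cp2ZrCl2-activated AlMe3 adds methyl and aluminium syn across the terminal alkyne of 13 with methyl on the internal carbon (Negishi carboalumination), giving alkenylalane 17 in which the C3 methyl group and the E geometry are already fixed. Zerovalent palladium then inserts in SN2 fashion into the oxygen-activated carbon–iodine bond of 16 to give an acyloxymethylpalladium iodide that has no β-hydrogen, the alkenyl group passes from aluminium (relayed by ZnCl2) to palladium, and reductive elimination with retention forms C1–C2. The closest known reaction types are the palladium- or nickel-catalysed coupling of carboalumination-derived alkenylalanes with benzylic and allylic chlorides, the uncatalysed capture of such alanes by chloromethyl methyl ether, and the reverse-polarity Negishi coupling of acyloxymethylzinc iodides with sp2 halides, which runs through the same (acyloxymethyl)(organyl)palladium intermediate; what has not been shown is a halomethyl carboxylate as electrophile for an alkenylalane. No ring is closed and no stereocentre is made, C10 is remote and untouched, and the only stereochemical issue, the C2=C3 geometry, is controlled by syn addition followed by stereoretentive transmetalation and reductive elimination. The step needs three selectivities: alkyne over alkene (the trisubstituted alkenes of 13 are inert to the Zr/Al reagent, and 16 with its cis alkenes is added only afterwards), alkenyl over methyl transfer (sp2 groups transmetalate faster, and free AlMe3 is stripped off first), and attack at CH2–iodine rather than at C=O (THF-complexed alkenyldialkylalanes leave esters alone at or below room temperature, and the weakly nucleophilic furylphosphine resists quaternisation).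

Compound list
1 | 2,4,4-trimethylcyclohex-2-en-1-one | CC1=CC(C)(C)CCC1=O | starting material
2 | (1R)-2,4,4-trimethylcyclohex-2-en-1-ol | O[C@@H]1CCC(C)(C)C=C1C | intermediate
3 | 1-ethoxyethenyl (1R)-2,4,4-trimethylcyclohex-2-en-1-yl ether (mixed ketene acetal) | C=C(OCC)O[C@@H]1CCC(C)(C)C=C1C | intermediate
4 | ethyl 2-[(1S)-2,6,6-trimethylcyclohex-2-en-1-yl]acetate | CCOC(=O)C[C@@H]1C(C)=CCCC1(C)C | intermediate
5 | 2-[(1S)-2,6,6-trimethylcyclohex-2-en-1-yl]ethan-1-ol | OCC[C@@H]1C(C)=CCCC1(C)C | intermediate
6 | (6S)-6-(2-iodoethyl)-1,5,5-trimethylcyclohex-1-ene | ICC[C@@H]1C(C)=CCCC1(C)C | intermediate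
7 | (6S)-6-(but-3-yn-1-yl)-1,5,5-trimethylcyclohex-1-ene | C#CCC[C@@H]1C(C)=CCCC1(C)C | intermediate
8 | dimethyl{(1E)-2-methyl-4-[(1S)-2,6,6-trimethylcyclohex-2-en-1-yl]but-1-en-1-yl}aluminium | C[Al](C)/C=C(\C)CC[C@@H]1C(C)=CCCC1(C)C | intermediate
9 | (6S)-6-[(3E)-4-iodo-3-methylbut-3-en-1-yl]-1,5,5-trimethylcyclohex-1-ene | I/C=C(\C)CC[C@@H]1C(C)=CCCC1(C)C | intermediate
10 | (4-bromobut-1-yn-1-yl)trimethylsilane | C[Si](C)(C)C#CCCBr | starting material
11 | [4-(trimethylsilyl)but-3-yn-1-yl]zinc bromide | C[Si](C)(C)C#CCC[Zn]Br | intermediate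
12 | trimethyl{(5E)-6-methyl-8-[(1S)-2,6,6-trimethylcyclohex-2-en-1-yl]oct-5-en-1-yn-1-yl}silane | C[Si](C)(C)C#CCC/C=C(\C)CC[C@@H]1C(C)=CCCC1(C)C | intermediate
13 | (6S)-1,5,5-trimethyl-6-[(3E)-3-methyloct-3-en-7-yn-1-yl]cyclohex-1-ene | C#CCC/C=C(\C)CC[C@@H]1C(C)=CCCC1(C)C | intermediate
14 | α-linolenic acid, (9Z,12Z,15Z)-octadeca-9,12,15-trienoic acid | CC/C=C\C/C=C\C/C=C\CCCCCCCC(=O)O | starting material
15 | chloromethyl (9Z,12Z,15Z)-octadeca-9,12,15-trienoate | CC/C=C\C/C=C\C/C=C\CCCCCCCC(=O)OCCl | intermediate
16 | iodomethyl (9Z,12Z,15Z)-octadeca-9,12,15-trienoate | CC/C=C\C/C=C\C/C=C\CCCCCCCC(=O)OCI | intermediate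
17 | dimethyl{(1E,5E)-2,6-dimethyl-8-[(1S)-2,6,6-trimethylcyclohex-2-en-1-yl]octa-1,5-dien-1-yl}aluminium | C[Al](C)/C=C(\C)CC/C=C(\C)CC[C@@H]1C(C)=CCCC1(C)C | intermediate
18 | (2E,6E)-3,7-dimethyl-9-[(1S)-2,6,6-trimethylcyclohex-2-en-1-yl]nona-2,6-dien-1-yl (9Z,12Z,15Z)-octadeca-9,12,15-trienoate | CC/C=C\C/C=C\C/C=C\CCCCCCCC(=O)OC/C=C(\C)CC/C=C(\C)CC[C@@H]1C(C)=CCCC1(C)C | target

Total step count: 11. Longest linear sequence: 9 (steps 1–8 and 11).

Steps most likely to fail

Step 11 (the labelled step).
- **Risk:** insertion of zerovalent palladium into 16 may be outrun by quaternisation of the phosphine or by methyl transfer from aluminium. Lewis-acid ionisation of the iodide, followed by attack on the electron-rich alkenes, is a further competing path.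
- **Fallback:** this uses reversed polarity and known chemistry, sets out from 13 and 16, and comes back at 18. Compound 13 is carboaluminated as in step 6 and alane 17 is quenched with iodine to give (6S)-6-[(3E,7E)-8-iodo-3,7-dimethylocta-3,7-dien-1-yl]-1,5,5-trimethylcyclohex-1-ene F1. Separately, 16 is stirred with activated Zn dust in THF to give {[(9Z,12Z,15Z)-octadeca-9,12,15-trienoyl]oxy}methylzinc iodide F2. Negishi coupling of F1 with F2 under Pd(PPh3)4 in THF then gives 18; acyloxymethylzinc iodides are established partners for sp2 halides.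

Step 2.
- **Risk:** the [3,3] shift must form a bond at a carbon flanked by the gem-dimethyl group. Heat- and acid-induced elimination, or ionisation of the allylic C–O bond with erosion of chirality transfer, may therefore compete.
- **Fallback:** an intermolecular anti-SN2′ substitution replaces the sigmatropic shift. It sets out from 1 and 10 and comes back at 7.
  - Because the copper reagent enters anti to the leaving group, the opposite carbinol configuration is needed. Compound 1 is therefore reduced with the enantiomeric (R)-1-methyl-3,3-diphenyltetrahydro-1H,3H-pyrrolo[1,2-c][1,3,2]oxazaborole and catecholborane to (1S)-2,4,4-trimethylcyclohex-2-en-1-ol F3.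
  - F3 is esterified with picolinic acid (DCC, DMAP) to (1S)-2,4,4-trimethylcyclohex-2-en-1-yl pyridine-2-carboxylate F4.
  - Compound 10 is converted with Mg in THF into [4-(trimethylsilyl)but-3-yn-1-yl]magnesium bromide F5. In the presence of CuBr·SMe2, F5 displaces the magnesium-chelated picolinate of F4 at the γ-carbon to give trimethyl{4-[(1S)-2,6,6-trimethylcyclohex-2-en-1-yl]but-1-yn-1-yl}silane F6.
  - K2CO3 in MeOH then gives 7.

Step 1.
- **Risk:** facial discrimination may be poor, because both arms of the ketone are ring carbons of similar bulk. Uncatalysed background reduction is a further risk.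
- **Fallback:** resolution through covalent diastereomers replaces asymmetric catalysis. It sets out from 1 and comes back at 2. Luche reduction (NaBH4, CeCl3·7H2O, MeOH) gives (±)-2,4,4-trimethylcyclohex-2-en-1-ol F7. Esterification with (S)-2-methoxy-2-phenylacetic acid (DCC, DMAP) gives (1R)-2,4,4-trimethylcyclohex-2-en-1-yl (2S)-2-methoxy-2-phenylacetate F8 together with its diastereomer (1S)-2,4,4-trimethylcyclohex-2-en-1-yl (2S)-2-methoxy-2-phenylacetate F9. F9 is removed by chromatography or crystallisation, and LiOH in aqueous THF releases 2 from F8.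

Further compounds
F1 | step 11 | (6S)-6-[(3E,7E)-8-iodo-3,7-dimethylocta-3,7-dien-1-yl]-1,5,5-trimethylcyclohex-1-ene | I/C=C(\C)CC/C=C(\C)CC[C@@H]1C(C)=CCCC1(C)C
F2 | step 11 | {[(9Z,12Z,15Z)-octadeca-9,12,15-trienoyl]oxy}methylzinc iodide | CC/C=C\C/C=C\C/C=C\CCCCCCCC(=O)OC[Zn]I
F3 | step 2 | (1S)-2,4,4-trimethylcyclohex-2-en-1-ol | O[C@H]1CCC(C)(C)C=C1C
F4 | step 2 | (1S)-2,4,4-trimethylcyclohex-2-en-1-yl pyridine-2-carboxylate | O=C(O[C@H]1CCC(C)(C)C=C1C)c1ccccn1
F5 | step 2 | [4-(trimethylsilyl)but-3-yn-1-yl]magnesium bromide | C[Si](C)(C)C#CCC[Mg]Br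
F6 | step 2 | trimethyl{4-[(1S)-2,6,6-trimethylcyclohex-2-en-1-yl]but-1-yn-1-yl}silane | C[Si](C)(C)C#CCC[C@@H]1C(C)=CCCC1(C)C
F7 | step 1 | (±)-2,4,4-trimethylcyclohex-2-en-1-ol | OC1CCC(C)(C)C=C1C
F8 | step 1 | (1R)-2,4,4-trimethylcyclohex-2-en-1-yl (2S)-2-methoxy-2-phenylacetate | CO[C@H](C(=O)O[C@@H]1CCC(C)(C)C=C1C)c1ccccc1
F9 | step 1 | (1S)-2,4,4-trimethylcyclohex-2-en-1-yl (2S)-2-methoxy-2-phenylacetate | CO[C@H](C(=O)O[C@H]1CCC(C)(C)C=C1C)c1ccccc1
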